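## The problem

The target **22** is a 3-pentylisocoumarin. Its benzo ring carries a free hydroxyl at C6 and, at C8, an ether oxygen to a second arene (C1'–C6') with a free hydroxyl at C2', a methoxyl at C4' and a pentyl chain at C6'. There is no stereocentre, so no centre can steer another. The only stereochemical element on the way is the geometry of an enol double bond in the precursor of the ring-forming step. The hard bond is the diaryl ether: C8 lies peri to the lactone carbonyl and C1' sits between two ortho substituents, so a late arene C–O coupling would join two crowded partners. Three phenolic oxygens must end up different (C6–OH and C2'–OH free, C4'–O methylated), so the differentiation has to be built in early. The enol lactone opens under strongly basic or nucleophilic conditions, its C3=C4 bond can be saturated by hydrogenation, and the electron-rich phenoxy ring is sensitive to oxidants. The feature that opens the structure is that the six benzo carbons pair as three two-carbon units (C4a/C5, C6/C7, C8/C8a), and the lactone chain C4a–C4=C3–O2–C1–C8a already links two of them. C8 then carries the ether oxygen on an alkyne carbon, where a phenol can be attached without any arene C–O coupling.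

## Retrosynthesis

**22 ⇒ 21 ⇒ 20.** The C2' benzyl ether is cut first (**21**), then the C6–O bond is traced back to a C6–B bond (**20**). A boronate is preferred over an oxygen substituent at C6 because it can enter on an alkyne carbon and is oxidised under conditions the lactone tolerates. Benzyl is chosen for C2'–O because it survives organolithium chemistry and can be removed by a Lewis acid without touching C3=C4 or the C4' methyl ether.

**20 ⇒ 18 + 19.** Three bonds are cut at once: C4a–C8a, C5–C6 and C7–C8. This opens the benzo ring and the lactone ring together and leaves the enol-ester-tethered diyne **18** and the ethynylboronate **19**. Cutting only the lactone (an alkynylbenzoate cyclisation) or only the ether bond would leave a pentasubstituted arene or a crowded C–O coupling to solve. Here every benzo substituent is preset on an sp carbon and the ether is already in place. The forward reaction must favour cross- over homo-trimerisation and must place boron on C6, next to the unsubstituted diyne terminus.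

**18 ⇒ 17 ⇒ 10 + 14.** The O2–C1 ester bond is cut, giving the aryloxypropiolic acid **10** (used as its chloride **15**) and the silyl-capped β,γ-ynone **14** (used as its enolate **16**). This is the one bond of the tether that can be made by acylation, and it joins two fragments of similar size. The silyl cap of **17** keeps the remote alkyne terminus inert during enolate chemistry. The forward step must acylate on oxygen and give the (Z)-enol ester, since only that isomer holds the two alkynes on the same side.

**10 ⇒ 8 ⇒ 6 + 7.** The C1–C8a bond is cut by carboxylation of an acetylide, and the C8–O bond is traced to the dichlorovinyl ether **8**, made from phenol **6** and trichloroethylene (**7**). The crowded ether oxygen is thus attached to a two-carbon unit by vinylic substitution, which is insensitive to the two ortho groups of **6**.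

**6 ⇒ 4 ⇒ 3 ⇒ 2 ⇒ 1.** The C1'–O bond is traced to a formyl group by Baeyer–Villiger oxidation of **4**. The aldehyde **2** comes from olivetol (**1**) by formylation between a hydroxyl and the pentyl chain. The formyl group does double duty: it marks the carbon that becomes C1', and its hydrogen bond to the ortho hydroxyl lets the para hydroxyl be methylated first (**3**) and the ortho one benzylated second (**4**).

**14 ⇒ 13 ⇒ 11 + 12.** The ynone is cut at C4–C3 to hexanal (**11**) and the silylated propargyl bromide **12**; the alcohol **13** is then oxidised.

## Roads not taken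

**Alternative 1:** Here the phenoxy ring is assembled, by cutting C1'–C6' and C2'–C3'. An aryloxymalonate A2, made by O-alkylation of a benzo-ring phenol, adds in Michael fashion to the enone A3. The methyl ketone enolate then closes onto an ester (Claisen) to give the six-membered 1,3-dione A1.
- Merits: the ether C–O bond is made by alkylation at sp3 carbon, the two ring oxygens emerge as different carbonyls, and every step is of a classical type.
- Weak points: the Michael step must create a fully substituted carbon bearing the aryloxy group next to the pentyl-bearing carbon, a crowded and reversible addition. A1 then needs loss of the ester, dehydrogenation to the arene and selective methylation of the C4' oxygen. The isocoumarin ring is still missing and must be grown from the toluamide by lateral metalation, acylation and lactonisation.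
- Comparison: this road rebuilds from acyclic pieces a ring that **1** supplies complete, and needs at least six operations after its key step against two in the chosen plan. Its key step is the safer one, since nothing in it is without precedent. The chosen plan sets against this that one step closes both isocoumarin rings with all substituents placed, and that a classical fallback is held ready.

**Alternative 2:** The benzo ring is cut at C8–C8a and C4a–C5. Diene A5 (from phenol **6** through a vinylogous ester and silylation of its cross-conjugated enolate) adds to the ynoate A6. The bicyclic adduct loses its two-carbon bridge on heating (Alder–Rickert) to give the resorcylate A4, and acid would then unmask the ketone and close the lactone.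
- Merits: regiochemistry is dictated electronically by a 1,3-dioxygenated diene, a well-documented pattern. C6–OH arrives free, and the sequence from **6** is about as short as the chosen one.
- Weak points: the cycloaddition must join the diene terminus carrying the doubly ortho-substituted aryloxy group to the ester-bearing alkyne carbon, and the extrusion step needs high temperature. A6 has a methylene between an alkyne and a ketal that isomerises readily to an allene. The lactone is closed in a separate acid step.
- Comparison: in precedent for the key step and in regiocontrol this road is stronger, and in length about equal. The chosen plan uses the same phenol **6** and the same idea of bringing the aryloxy group in on a π-component. It sets against Alternative 2 that it closes the lactone in the same event at ambient temperature, discards no carbon, and leaves a boronate at C6 that oxidises under mild conditions.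

**Alternative 3:** The phenoxy ring is again the one assembled. Wolff rearrangement of the diazo ketone A8 gives a vinylketene, which adds methoxyethyne (A9) in a [2+2] sense. Ring opening and 6π closure then give A7, forming C2'–C3', C4'–C5' and C1'–C2'.
- Merits: C2'–OH appears free and C4'–OMe in place without protecting-group work on that ring. The regiochemistry of ketene–alkoxyalkyne addition is reliable, and only one benzyl group remains.
- Weak points: A8 presupposes a complete 8-hydroxyisocoumarin, whose hydroxyl is hydrogen-bonded to the lactone carbonyl and must still be vinylated. Diazo transfer and the Wolff step must run in the presence of the isocoumarin chromophore and enol lactone. A9 is volatile and unstable.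
- Comparison: this road differentiates the phenoxy oxygens more elegantly, whereas the chosen plan needs a methylation, a benzylation and a debenzylation. Those three steps are routine, however, and the chosen plan spends its key step on the ring that cannot be bought, not on the one that **1** provides.

Key step: step 11

Assumption: 3-bromo-1-(trimethylsilyl)prop-1-yne (**12**) and the pinacol ethynylboronate (**19**) are treated as purchasable; **19** is used as a fresh solution because it oligomerises on storage.

## Route

Step 1
Reactants: 1 olivetol (5-pentylbenzene-1,3-diol)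
Product: 2 2,4-dihydroxy-6-pentylbenzaldehyde
Conditions: POCl3, DMF, 0 °C to rt; then ice/H2O
Reagents that add atoms: N,N-dimethylformamide, CN(C)C=O; water, O
Why: Vilsmeier–Haack formylation of a 5-alkylresorcinol goes para to one hydroxyl and ortho to the other, between hydroxyl and alkyl chain, not at the crowded carbon between the two hydroxyls.

Step 2
Reactants: 2 2,4-dihydroxy-6-pentylbenzaldehyde
Product: 3 2-hydroxy-4-methoxy-6-pentylbenzaldehyde
Conditions: MeI (1.05 equiv), K2CO3, acetone, rt
Reagents that add atoms: iodomethane, CI
Why: Williamson etherification; the ortho hydroxyl is held in a hydrogen bond to the aldehyde, so the para hydroxyl is the more acidic and is alkylated selectively.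

Step 3
Reactants: 3 2-hydroxy-4-methoxy-6-pentylbenzaldehyde
Product: 4 2-(benzyloxy)-4-methoxy-6-pentylbenzaldehyde
Conditions: BnBr, K2CO3, DMF, 60 °C
Reagents that add atoms: benzyl bromide, BrCc1ccccc1
Why: Williamson etherification of the remaining chelated phenol under slightly more forcing conditions; nothing else in the molecule is alkylated.

Step 4
Reactants: 4 2-(benzyloxy)-4-methoxy-6-pentylbenzaldehyde
Product: 6 2-(benzyloxy)-4-methoxy-6-pentylphenol, via aryl formate 5 (not isolated)
Conditions: mCPBA, CH2Cl2, 0 °C to rt; then K2CO3 (cat.), MeOH, rt
Reagents that add atoms: 3-chloroperbenzoic acid, OOC(=O)c1cccc(Cl)c1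
Why: Baeyer–Villiger (Dakin-type) oxidation; the electron-rich aryl group with ortho and para alkoxy donors migrates in preference to hydrogen, and the formate is cleaved by mild methanolysis.

Step 5
Reactants: 6 2-(benzyloxy)-4-methoxy-6-pentylphenol; 7 trichloroethylene
Product: 8 1-(benzyloxy)-2-{[(E)-1,2-dichloroethenyl]oxy}-5-methoxy-3-pentylbenzene
Conditions: K2CO3, DMF, 70 °C
Reagents that add atoms: none
Why: Base-mediated vinylic substitution of trichloroethylene by a phenoxide, the standard entry to aryl 1,2-dichlorovinyl ethers; oxygen and hydrogen add anti, which gives the (E)-isomer, and the reaction tolerates ortho substituents on the phenol.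

Step 6
Reactants: 8 1-(benzyloxy)-2-{[(E)-1,2-dichloroethenyl]oxy}-5-methoxy-3-pentylbenzene
Product: 10 3-[2-(benzyloxy)-4-methoxy-6-pentylphenoxy]prop-2-ynoic acid, via lithium aryloxyacetylide 9 (not isolated)
Conditions: n-BuLi (2.2 equiv), THF, –78 to –40 °C; CO2 (g), –78 to 0 °C; cold 1 M HCl to pH 3
Reagents that add atoms: carbon dioxide, O=C=O
Why: Elimination of HCl and chlorine–lithium exchange convert the dichlorovinyl ether into the lithium ynol-ether acetylide, and carboxylation of a lithium acetylide is routine; the benzyl ether is inert to n-BuLi at these temperatures.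

Step 7
Reactants: 11 hexanal; 12 3-bromo-1-(trimethylsilyl)prop-1-yne
Product: 13 1-(trimethylsilyl)non-1-yn-4-ol (racemic)
Conditions: Zn dust, THF, 0 °C to rt; aq. NH4Cl
Reagents that add atoms: none
Why: Barbier propargylation; the allenylzinc species adds through its γ-carbon to give the homopropargylic alcohol, and the silyl cap suppresses the allenyl carbinol. The carbinol centre is racemic and is removed in step 8.

Step 8
Reactants: 13 1-(trimethylsilyl)non-1-yn-4-ol
Product: 14 1-(trimethylsilyl)non-1-yn-4-one
Conditions: Dess–Martin periodinane, NaHCO3, CH2Cl2, 0 °C to rt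
Reagents that add atoms: none
Why: Dess–Martin oxidation under bicarbonate buffer is neutral enough to give the β,γ-alkynyl ketone without isomerisation to the allenyl ketone.

Step 9
Reactants: 10 3-[2-(benzyloxy)-4-methoxy-6-pentylphenoxy]prop-2-ynoic acid; 14 1-(trimethylsilyl)non-1-yn-4-one
Product: 17 (Z)-1-(trimethylsilyl)non-3-en-1-yn-4-yl 3-[2-(benzyloxy)-4-methoxy-6-pentylphenoxy]prop-2-ynoate, via acid chloride 15 (not isolated), via potassium (Z)-enolate 16 (not isolated)
Conditions: 10, 1-chloro-N,N,2-trimethylprop-1-en-1-amine, CH2Cl2, 0 °C; separately 14, KN(SiMe3)2, THF, –78 °C; then 15 added at –78 °C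
Reagents that add atoms: none
Why: O-acylation of a potassium enolate by an acid chloride gives the enol ester. Deprotonation at the doubly activated propargylic carbon should give the enolate with oxygen and alkynyl cis (the slim alkyne avoids the pentyl chain), and that geometry carries into the (Z)-ester. The chloroenamine forms the acid chloride without HCl, which would add to the ynol ether.

Step 10
Reactants: 17 (Z)-1-(trimethylsilyl)non-3-en-1-yn-4-yl 3-[2-(benzyloxy)-4-methoxy-6-pentylphenoxy]prop-2-ynoate
Product: 18 (Z)-non-3-en-1-yn-4-yl 3-[2-(benzyloxy)-4-methoxy-6-pentylphenoxy]prop-2-ynoate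
Conditions: Bu4NF, AcOH (1:1), THF, –20 to 0 °C
Reagents that add atoms: none
Why: Fluoride-induced protodesilylation of an alkynylsilane; buffering with acetic acid keeps the medium non-basic so that the enol ester and the polarised ynoate are not attacked.

Step 11
Reactants: 18 (Z)-non-3-en-1-yn-4-yl 3-[2-(benzyloxy)-4-methoxy-6-pentylphenoxy]prop-2-ynoate; 19 2-ethynyl-4,4,5,5-tetramethyl-1,3,2-dioxaborolane
Product: 20 8-[2-(benzyloxy)-4-methoxy-6-pentylphenoxy]-3-pentyl-6-(4,4,5,5-tetramethyl-1,3,2-dioxaborolan-2-yl)-1H-isochromen-1-one
Conditions: [Rh(cod)2]BF4 (5 mol%), rac-BINAP (5 mol%), pre-activated with H2, CH2Cl2, rt; 18 added slowly to 19 (3 equiv)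
Reagents that add atoms: none
Why: Proposed new method: cationic monovalent rhodium with BINAP should couple the two tethered alkynes of 18 oxidatively to a rhodacyclopentadiene (trivalent rhodium); this forms C4a–C8a and closes the six-membered lactone as a ring fused to the metallacycle. Insertion of 19 and reductive elimination then form C5–C6 and C7–C8 and close the benzo ring, an overall [2+2+2] annulation. The closest known reaction type is the cyclotrimerisation of ester-tethered diynes with alkynylboronates to benzo-fused lactones under this catalyst or under Cp*RuCl(cod); an enol ester as tether and an aryloxy-substituted ynoate terminus have not been shown. The (Z)-alkene and the sp2 atoms of the tether hold the alkynes close, and an enol ester reaches the reactive s-cis conformer more easily than an alkyl ester. The step needs regiocontrol: the boryl-bearing carbon of 19 should bond to the unsubstituted terminus C5 and its CH carbon to C8, which carries the bulky aryloxy group, the usual meta outcome for a diyne with one substituted terminus and a terminal alkyne. It also needs cross- over homo-trimerisation, which slow addition of 18 to excess 19 and the preference of the metal for the electron-poor ynoate in the first coupling should secure. No stereocentre is formed.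

Step 12
Reactants: 20 8-[2-(benzyloxy)-4-methoxy-6-pentylphenoxy]-3-pentyl-6-(4,4,5,5-tetramethyl-1,3,2-dioxaborolan-2-yl)-1H-isochromen-1-one
Product: 21 8-[2-(benzyloxy)-4-methoxy-6-pentylphenoxy]-6-hydroxy-3-pentyl-1H-isochromen-1-one
Conditions: 30% aq. H2O2, NaHCO3, THF/H2O, 0 °C to rt
Reagents that add atoms: hydrogen peroxide, OO
Why: Ipso-oxidation of an arylboronate by hydroperoxide with 1,2-aryl shift from boron to oxygen; bicarbonate is basic enough to activate the peroxide but too mild to open the enol lactone.

Step 13
Reactants: 21 8-[2-(benzyloxy)-4-methoxy-6-pentylphenoxy]-6-hydroxy-3-pentyl-1H-isochromen-1-one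
Product: 22 6-hydroxy-8-(2-hydroxy-4-methoxy-6-pentylphenoxy)-3-pentyl-1H-isochromen-1-one (CNP0409817.0)
Conditions: BCl3, pentamethylbenzene, CH2Cl2, –78 °C; then MeOH, aq. work-up
Reagents that add atoms: none
Why: Lewis-acid cleavage of an aryl benzyl ether with pentamethylbenzene as benzyl-cation scavenger; at –78 °C the aryl methyl ether, the diaryl ether and the lactone are untouched, and hydrogenolysis, which could saturate C3=C4, is avoided.

## Compound list

1 | olivetol (5-pentylbenzene-1,3-diol) | CCCCCc1cc(O)cc(O)c1 | starting material
2 | 2,4-dihydroxy-6-pentylbenzaldehyde | CCCCCc1cc(O)cc(O)c1C=O | intermediate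
3 | 2-hydroxy-4-methoxy-6-pentylbenzaldehyde | CCCCCc1cc(OC)cc(O)c1C=O | intermediate
4 | 2-(benzyloxy)-4-methoxy-6-pentylbenzaldehyde | CCCCCc1cc(OC)cc(OCc2ccccc2)c1C=O | intermediate
5 | 2-(benzyloxy)-4-methoxy-6-pentylphenyl formate | CCCCCc1cc(OC)cc(OCc2ccccc2)c1OC=O | intermediate
6 | 2-(benzyloxy)-4-methoxy-6-pentylphenol | CCCCCc1cc(OC)cc(OCc2ccccc2)c1O | intermediate
7 | trichloroethylene | ClC=C(Cl)Cl | starting material
8 | 1-(benzyloxy)-2-{[(E)-1,2-dichloroethenyl]oxy}-5-methoxy-3-pentylbenzene | CCCCCc1cc(OC)cc(OCc2ccccc2)c1O/C(Cl)=C\Cl | intermediate
9 | lithium 2-[2-(benzyloxy)-4-methoxy-6-pentylphenoxy]ethynide | [Li]C#COc1c(OCc2ccccc2)cc(OC)cc1CCCCC | intermediate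
10 | 3-[2-(benzyloxy)-4-methoxy-6-pentylphenoxy]prop-2-ynoic acid | OC(=O)C#COc1c(OCc2ccccc2)cc(OC)cc1CCCCC | intermediate
11 | hexanal | CCCCCC=O | starting material
12 | 3-bromo-1-(trimethylsilyl)prop-1-yne | C[Si](C)(C)C#CCBr | starting material
13 | 1-(trimethylsilyl)non-1-yn-4-ol (racemic) | CCCCCC(O)CC#C[Si](C)(C)C | intermediate
14 | 1-(trimethylsilyl)non-1-yn-4-one | CCCCCC(=O)CC#C[Si](C)(C)C | intermediate
15 | 3-[2-(benzyloxy)-4-methoxy-6-pentylphenoxy]prop-2-ynoyl chloride | ClC(=O)C#COc1c(OCc2ccccc2)cc(OC)cc1CCCCC | intermediate
16 | potassium (Z)-1-(trimethylsilyl)non-3-en-1-yn-4-olate | CCCCC/C([O-])=C/C#C[Si](C)(C)C.[K+] | intermediate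
17 | (Z)-1-(trimethylsilyl)non-3-en-1-yn-4-yl 3-[2-(benzyloxy)-4-methoxy-6-pentylphenoxy]prop-2-ynoate | C[Si](C)(C)C#C/C=C(/CCCCC)OC(=O)C#COc1c(OCc2ccccc2)cc(OC)cc1CCCCC | intermediate
18 | (Z)-non-3-en-1-yn-4-yl 3-[2-(benzyloxy)-4-methoxy-6-pentylphenoxy]prop-2-ynoate | C#C/C=C(/CCCCC)OC(=O)C#COc1c(OCc2ccccc2)cc(OC)cc1CCCCC | intermediate
19 | 2-ethynyl-4,4,5,5-tetramethyl-1,3,2-dioxaborolane | C#CB1OC(C)(C)C(C)(C)O1 | starting material
20 | 8-[2-(benzyloxy)-4-methoxy-6-pentylphenoxy]-3-pentyl-6-(4,4,5,5-tetramethyl-1,3,2-dioxaborolan-2-yl)-1H-isochromen-1-one | CCCCCc1cc2cc(B3OC(C)(C)C(C)(C)O3)cc(Oc3c(OCc4ccccc4)cc(OC)cc3CCCCC)c2c(=O)o1 | intermediate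
21 | 8-[2-(benzyloxy)-4-methoxy-6-pentylphenoxy]-6-hydroxy-3-pentyl-1H-isochromen-1-one | CCCCCc1cc2cc(O)cc(Oc3c(OCc4ccccc4)cc(OC)cc3CCCCC)c2c(=O)o1 | intermediate
22 | 6-hydroxy-8-(2-hydroxy-4-methoxy-6-pentylphenoxy)-3-pentyl-1H-isochromen-1-one | CCCCCc1cc2cc(O)cc(Oc3c(O)cc(OC)cc3CCCCC)c2c(=O)o1 | target

## Step count and risks

Total step count: 13. Longest linear sequence: 11 steps (steps 1–6 and 9–13, from olivetol).

**Step 11 (key step, new method).** The oxidative coupling of the two tethered alkynes may be slow, because the ester rests in its s-trans conformer and the aryloxy-ynoate is a polarised, hindered alkyne. In that case homo-trimerisation of 19 and oligomerisation through the terminal alkyne of 18 take over. Regiochemical leakage towards boron at C7 and protodeboronation are further risks.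

Fallback with known chemistry, setting out from phenol 6 and returning at 22:
- Nucleophilic aromatic substitution of 6 on commercial 4-(benzyloxy)-2-fluorobenzaldehyde (K2CO3, DMF, heat), which is insensitive to the ortho groups of the phenol, would give 4-(benzyloxy)-2-[2-(benzyloxy)-4-methoxy-6-pentylphenoxy]benzaldehyde F1.
- Pinnick oxidation would give the benzoic acid F2.
- Carboxylate-directed C–H activation at the only free ortho position with [Cp*RhCl2]2 (trivalent rhodium) and the sulfoxonium ylide 1-[dimethyl(oxo)-λ6-sulfanylidene]heptan-2-one F3 would annulate the pyranone ring. F3 is made by acylating dimethylsulfoxonium methylide with hexanoyl chloride. The product is 6-(benzyloxy)-8-[2-(benzyloxy)-4-methoxy-6-pentylphenoxy]-3-pentyl-1H-isochromen-1-one F4.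
- BCl3 with pentamethylbenzene would remove both benzyl groups to give 22.

**Step 9.** Acylation may occur on carbon (C3 or the silyl-bearing C1 of the propargyl/allenyl-type anion) instead of oxygen, the enolate geometry may erode, and the enolate may add to the β-carbon of the ynoate.

Fallback, setting out from 14 and 10 and returning at 17: soft enolisation of 14 (Me3SiOTf, Et3N) gives the thermodynamic silyl enol ether trimethyl{[(3Z)-1-(trimethylsilyl)non-3-en-1-yn-4-yl]oxy}silane F5. Its geometry can be checked and the isomer purified. Cleavage with MeLi at low temperature regenerates a geometrically defined lithium enolate, which is acylated on oxygen with 15 in THF/DMPU to give 17.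

**Step 6.** Hydration of the ynol ether or decarboxylation may occur while the acid 10 is liberated and handled.

Fallback that avoids the free acid, setting out from 8 and 14 and returning at 17: enolate 16 is trapped on oxygen with 4-nitrophenyl chloroformate to give 4-nitrophenyl (Z)-1-(trimethylsilyl)non-3-en-1-yn-4-yl carbonate F6. The acetylide 9, generated from 8 as in step 6, is added to F6 at –78 °C. The tetrahedral intermediate expels the better leaving group, 4-nitrophenoxide, and 17 results.

**Step 10.** Fluoride or adventitious base may cleave the activated enol ester or add to the ynoate during desilylation.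

Fallback that needs no silyl cap, setting out from 11 and 15 and returning at 18: Barbier reaction of 11 with propargyl bromide and Zn gives non-1-yn-4-ol F7. Dess–Martin oxidation gives non-1-yn-4-one F8. Deprotonation with one equivalent of KN(SiMe3)2 at –78 °C, where the propargylic α-carbon is far more acidic than the alkyne C–H, and O-acylation with 15 give 18 directly.

## Further compounds

F1 | step 11 | 4-(benzyloxy)-2-[2-(benzyloxy)-4-methoxy-6-pentylphenoxy]benzaldehyde | O=Cc1ccc(OCc2ccccc2)cc1Oc1c(OCc2ccccc2)cc(OC)cc1CCCCC
F2 | step 11 | 4-(benzyloxy)-2-[2-(benzyloxy)-4-methoxy-6-pentylphenoxy]benzoic acid | OC(=O)c1ccc(OCc2ccccc2)cc1Oc1c(OCc2ccccc2)cc(OC)cc1CCCCC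
F3 | step 11 | 1-[dimethyl(oxo)-λ6-sulfanylidene]heptan-2-one | CCCCCC(=O)C=S(C)(C)=O
F4 | step 11 | 6-(benzyloxy)-8-[2-(benzyloxy)-4-methoxy-6-pentylphenoxy]-3-pentyl-1H-isochromen-1-one | CCCCCc1cc2cc(OCc3ccccc3)cc(Oc3c(OCc4ccccc4)cc(OC)cc3CCCCC)c2c(=O)o1
F5 | step 9 | trimethyl{[(3Z)-1-(trimethylsilyl)non-3-en-1-yn-4-yl]oxy}silane | C[Si](C)(C)C#C/C=C(/CCCCC)O[Si](C)(C)C
F6 | step 6 | 4-nitrophenyl (Z)-1-(trimethylsilyl)non-3-en-1-yn-4-yl carbonate | C[Si](C)(C)C#C/C=C(/CCCCC)OC(=O)Oc1ccc(cc1)[N+](=O)[O-]
F7 | step 10 | non-1-yn-4-ol (racemic) | CCCCCC(O)CC#C
F8 | step 10 | non-1-yn-4-one | CCCCCC(=O)CC#C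
A1 | alternative 1 | methyl 1-[5-(benzyloxy)-2-(diethylcarbamoyl)-3-methylphenoxy]-2,4-dioxo-6-pentylcyclohexane-1-carboxylate (racemic, one diastereomer drawn, either serves) | CCCCC[C@@H]1CC(=O)CC(=O)[C@]1(Oc2cc(OCc3ccccc3)cc(C)c2C(=O)N(CC)CC)C(=O)OC
A2 | alternative 1 | dimethyl 2-[5-(benzyloxy)-2-(diethylcarbamoyl)-3-methylphenoxy]propanedioate | COC(=O)C(Oc1cc(OCc2ccccc2)cc(C)c1C(=O)N(CC)CC)C(=O)OC
A3 | alternative 1 | (E)-non-3-en-2-one | CCCCC/C=C/C(C)=O
A4 | alternative 2 | methyl 2-[2-(benzyloxy)-4-methoxy-6-pentylphenoxy]-4-hydroxy-6-[(2-pentyl-1,3-dioxolan-2-yl)methyl]benzoate | COC(=O)c1c(CC2(CCCCC)OCCO2)cc(O)cc1Oc1c(OCc2ccccc2)cc(OC)cc1CCCCC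
A5 | alternative 2 | tert-butyl({3-[2-(benzyloxy)-4-methoxy-6-pentylphenoxy]cyclohexa-1,3-dien-1-yl}oxy)dimethylsilane | CCCCCc1cc(OC)cc(OCc2ccccc2)c1OC1=CC(O[Si](C)(C)C(C)(C)C)=CCC1
A6 | alternative 2 | methyl 4-(2-pentyl-1,3-dioxolan-2-yl)but-2-ynoate | COC(=O)C#CCC1(CCCCC)OCCO1
A7 | alternative 3 | 6-(benzyloxy)-8-(2-hydroxy-4-methoxy-6-pentylphenoxy)-3-pentyl-1H-isochromen-1-one | CCCCCc1cc2cc(OCc3ccccc3)cc(Oc3c(O)cc(OC)cc3CCCCC)c2c(=O)o1
A8 | alternative 3 | 6-(benzyloxy)-8-{[2-(2-diazoacetyl)hept-1-en-1-yl]oxy}-3-pentyl-1H-isochromen-1-one (alkene geometry not fixed) | CCCCCC(=COc1cc(OCc2ccccc2)cc2cc(CCCCC)oc(=O)c12)C(=O)C=[N+]=[N-]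
A9 | alternative 3 | methoxyethyne | COC#C
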